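## Retrosynthetic overview

1. Target 8 ⇐ 7 by hydrogenolysis of two O-benzyl groups.
2. 7 ⇐ 5 by forming the C4–C4a bond, which closes the lactone ring, in an anodic Ph3P-mediated dehydrative SN2 ring closure (inversion, S → R).
3. 5 ⇐ 3 + 4 by esterifying a chelated OH; this ester oxygen becomes O1, which fixes the 8-acyl regiochemistry, and the stereocentre is bought in 4.
4. 3 ⇐ 1 + 2 by benzylating the two non-chelated OH groups of phloretin, so the 6-acyl lactone isomer cannot form.
5. Ring order: both benzene rings are bought; the dihydropyranone ring is the only ring made (step 3).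

Assumption: phloretin and (S)-3-hydroxy-3-phenylpropanoic acid are purchased; the target stereocentre C4 is R by CIP analysis of the given SMILES.

## Route

Step 1
Reactants: 1 phloretin; 2 benzyl bromide
Product: 3 1-[4-(benzyloxy)-2,6-dihydroxyphenyl]-3-[4-(benzyloxy)phenyl]propan-1-one
Conditions: BnBr (2.1 eq), K2CO3 (2.2 eq), acetone, reflux
Reagents that add atoms: benzyl bromide (2), BrCc1ccccc1
Why: Williamson ether synthesis; the two OH groups hydrogen-bonded to the ketone are much less acidic and nucleophilic than the 4'-OH and 4-OH, so two equivalents alkylate only the non-chelated phenols.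

Step 2
Reactants: 3 1-[4-(benzyloxy)-2,6-dihydroxyphenyl]-3-[4-(benzyloxy)phenyl]propan-1-one; 4 (S)-3-hydroxy-3-phenylpropanoic acid
Product: 5 5-(benzyloxy)-2-{3-[4-(benzyloxy)phenyl]propanoyl}-3-hydroxyphenyl (3S)-3-hydroxy-3-phenylpropanoate
Conditions: EDC·HCl (1.3 eq), DMAP (0.2 eq), CH2Cl2, 0 °C to rt, slow addition of 4
Reagents that add atoms: none
Why: Steglich esterification of an o-acylphenol; the two chelated OH groups of 3 are equivalent, the second is deactivated after the first acylation, and the carbinol stereocentre is not involved.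

Step 3
Reactants: 5 5-(benzyloxy)-2-{3-[4-(benzyloxy)phenyl]propanoyl}-3-hydroxyphenyl (3S)-3-hydroxy-3-phenylpropanoate
Product: 7 (4R)-5-(benzyloxy)-8-{3-[4-(benzyloxy)phenyl]propanoyl}-7-hydroxy-4-phenyl-3,4-dihydro-2H-chromen-2-one, via alkoxytriphenylphosphonium tetrafluoroborate 6 (not isolated)
Conditions: PPh3 (1.5 eq), 2,6-lutidine (2 eq), nBu4NBF4 (0.1 M), CH2Cl2, graphite(+)|Pt(−), undivided cell, 5 mA cm−2, 2.2 F mol−1, 0 °C to rt
Reagents that add atoms: none
Why: Proposed new method: anodic two-electron oxidation of PPh3 (oxidised well below the acyl-deactivated phenol ring) in the presence of the secondary alcohol gives alkoxyphosphonium ion 6 without the basic hydrazide of a classical Mitsunobu reaction (so E1cB to the cinnamate is disfavoured); the only ring carbon within reach, ortho to the ester oxygen and para to the lutidine-hydrogen-bonded free OH, then displaces Ph3P=O from the benzylic carbon in a 6-exo-tet SN2 step with inversion (S → R), and the proton lost on rearomatisation is reduced to H2 at the cathode; the closest known reaction types are the anodic Mitsunobu-type activation of alcohols by PPh3 (alkoxyphosphonium displaced by O, N and halide nucleophiles with inversion) and intramolecular phenol C-alkylation with aryl participation, which have not been combined for an arene carbon nucleophile.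

Step 4
Reactants: 7 (4R)-5-(benzyloxy)-8-{3-[4-(benzyloxy)phenyl]propanoyl}-7-hydroxy-4-phenyl-3,4-dihydro-2H-chromen-2-one
Product: 8 (4R)-5,7-dihydroxy-8-[3-(4-hydroxyphenyl)propanoyl]-4-phenyl-3,4-dihydro-2H-chromen-2-one
Conditions: H2 (1 atm), 10% Pd/C, EtOAc, rt
Reagents that add atoms: none
Why: Hydrogenolysis of aryl benzyl ethers under neutral aprotic conditions, which leaves the chelated aryl ketone, the lactone (no ring opening, so no migration to the 6-acyl isomer) and the non-acidic C4 stereocentre untouched.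

## Compound list

1 | phloretin, 3-(4-hydroxyphenyl)-1-(2,4,6-trihydroxyphenyl)propan-1-one | O=C(CCc1ccc(O)cc1)c1c(O)cc(O)cc1O | starting material
2 | benzyl bromide | BrCc1ccccc1 | starting material
3 | 1-[4-(benzyloxy)-2,6-dihydroxyphenyl]-3-[4-(benzyloxy)phenyl]propan-1-one (4,4'-di-O-benzylphloretin) | O=C(CCc1ccc(OCc2ccccc2)cc1)c1c(O)cc(OCc2ccccc2)cc1O | intermediate
4 | (S)-3-hydroxy-3-phenylpropanoic acid | OC(=O)C[C@H](O)c1ccccc1 | starting material
5 | 5-(benzyloxy)-2-{3-[4-(benzyloxy)phenyl]propanoyl}-3-hydroxyphenyl (3S)-3-hydroxy-3-phenylpropanoate | O=C(C[C@H](O)c1ccccc1)Oc1cc(OCc2ccccc2)cc(O)c1C(=O)CCc1ccc(OCc2ccccc2)cc1 | intermediate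
6 | {[(1S)-3-[5-(benzyloxy)-2-{3-[4-(benzyloxy)phenyl]propanoyl}-3-hydroxyphenoxy]-3-oxo-1-phenylpropyl]oxy}triphenylphosphonium tetrafluoroborate | O=C(C[C@H](O[P+](c1ccccc1)(c1ccccc1)c1ccccc1)c1ccccc1)Oc1cc(OCc2ccccc2)cc(O)c1C(=O)CCc1ccc(OCc2ccccc2)cc1.F[B-](F)(F)F | intermediate
7 | (4R)-5-(benzyloxy)-8-{3-[4-(benzyloxy)phenyl]propanoyl}-7-hydroxy-4-phenyl-3,4-dihydro-2H-chromen-2-one | O=C1C[C@H](c2ccccc2)c2c(OCc3ccccc3)cc(O)c(C(=O)CCc3ccc(OCc4ccccc4)cc3)c2O1 | intermediate
8 | (4R)-5,7-dihydroxy-8-[3-(4-hydroxyphenyl)propanoyl]-4-phenyl-3,4-dihydro-2H-chromen-2-one | O=C1C[C@H](c2ccccc2)c2c(O)cc(O)c(C(=O)CCc3ccc(O)cc3)c2O1 | target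

## Step count and risks

Total steps: 4. Longest linear sequence: 4.

**Step 3 (proposed new anodic ring closure).** The risks are elimination of the phosphonium ion to the aryl cinnamate (which would cyclise to racemic material), partial SN1 ionisation at the benzylic carbon eroding the ee, the ester having to adopt the less favoured s-trans geometry for ring closure, and competing anodic oxidation of the phenol. The ee of 7 should be checked by chiral HPLC against a racemic sample.

The fallback uses known chemistry, sets out from 3 and returns at 7. Compound 3 is reacted with purchased methyl (2S,3R)-3-phenyloxirane-2-carboxylate (trans, COC(=O)[C@H]1O[C@@H]1c1ccccc1) under BF3·OEt2 in CH2Cl2 at −40 °C (or in hexafluoroisopropanol). Friedel–Crafts opening of the epoxide at the benzylic carbon with inversion gives methyl (2S,3R)-3-[6-(benzyloxy)-3-{3-[4-(benzyloxy)phenyl]propanoyl}-2,4-dihydroxyphenyl]-2-hydroxy-3-phenylpropanoate F1. Any diastereomer from partial retention is removed by chromatography, because the C2 carbinol centre is still present. Warming F1 with catalytic TsOH in toluene closes the lactone onto the only adjacent free OH and gives (3S,4R)-5-(benzyloxy)-8-{3-[4-(benzyloxy)phenyl]propanoyl}-3,7-dihydroxy-4-phenyl-3,4-dihydro-2H-chromen-2-one F2. Phenyl chlorothionoformate and pyridine acylate the secondary alcohol in preference to the chelated phenol and give O-[(3S,4R)-5-(benzyloxy)-8-{3-[4-(benzyloxy)phenyl]propanoyl}-7-hydroxy-2-oxo-4-phenyl-3,4-dihydro-2H-chromen-3-yl] O-phenyl carbonothioate F3. Barton–McCombie deoxygenation (Bu3SnH, AIBN, toluene, 90 °C) removes the C3 oxygen without touching C4 and delivers 7.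

**Step 2 (esterification of a chelated phenol with an unprotected β-hydroxy acid).** The risks are self-esterification or dehydration of 4 and sluggish acylation of the hydrogen-bonded OH.

The fallback sets out from 4 and returns at 5. Acid 4 is silylated with TBSCl and imidazole in DMF to tert-butyldimethylsilyl (3S)-3-[(tert-butyldimethylsilyl)oxy]-3-phenylpropanoate F4. The silyl ester is cleaved with K2CO3 in aqueous methanol to (3S)-3-[(tert-butyldimethylsilyl)oxy]-3-phenylpropanoic acid F5. This acid, which can no longer self-condense, is coupled with 3 (EDC·HCl, DMAP, CH2Cl2) to give 5-(benzyloxy)-2-{3-[4-(benzyloxy)phenyl]propanoyl}-3-hydroxyphenyl (3S)-3-[(tert-butyldimethylsilyl)oxy]-3-phenylpropanoate F6. HF·pyridine in THF at 0 °C removes the silyl ether to give 5.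

**Step 1 (selective double benzylation).** The risks are mixtures of mono-, di- and tri-benzyl ethers and some ring C-benzylation.

The fallback sets out from 1 and returns at 3. Phloretin is exhaustively benzylated (excess BnBr, K2CO3, DMF, 80 °C) to 3-[4-(benzyloxy)phenyl]-1-[2,4,6-tris(benzyloxy)phenyl]propan-1-one F7. The two benzyl ethers ortho to the ketone are then cleaved selectively by chelation-directed debenzylation with BCl3 (2.2 eq, CH2Cl2, −78 °C), which leaves the two remote benzyl ethers and gives 3.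

## Further compounds

F1 | step 3 | methyl (2S,3R)-3-[6-(benzyloxy)-3-{3-[4-(benzyloxy)phenyl]propanoyl}-2,4-dihydroxyphenyl]-2-hydroxy-3-phenylpropanoate | COC(=O)[C@@H](O)[C@H](c1ccccc1)c1c(O)c(C(=O)CCc2ccc(OCc3ccccc3)cc2)c(O)cc1OCc1ccccc1
F2 | step 3 | (3S,4R)-5-(benzyloxy)-8-{3-[4-(benzyloxy)phenyl]propanoyl}-3,7-dihydroxy-4-phenyl-3,4-dihydro-2H-chromen-2-one | O=C1[C@@H](O)[C@H](c2ccccc2)c2c(OCc3ccccc3)cc(O)c(C(=O)CCc3ccc(OCc4ccccc4)cc3)c2O1
F3 | step 3 | O-[(3S,4R)-5-(benzyloxy)-8-{3-[4-(benzyloxy)phenyl]propanoyl}-7-hydroxy-2-oxo-4-phenyl-3,4-dihydro-2H-chromen-3-yl] O-phenyl carbonothioate | O=C1[C@@H](OC(=S)Oc2ccccc2)[C@H](c2ccccc2)c2c(OCc3ccccc3)cc(O)c(C(=O)CCc3ccc(OCc4ccccc4)cc3)c2O1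
F4 | step 2 | tert-butyldimethylsilyl (3S)-3-[(tert-butyldimethylsilyl)oxy]-3-phenylpropanoate | CC(C)(C)[Si](C)(C)OC(=O)C[C@H](O[Si](C)(C)C(C)(C)C)c1ccccc1
F5 | step 2 | (3S)-3-[(tert-butyldimethylsilyl)oxy]-3-phenylpropanoic acid | OC(=O)C[C@H](O[Si](C)(C)C(C)(C)C)c1ccccc1
F6 | step 2 | 5-(benzyloxy)-2-{3-[4-(benzyloxy)phenyl]propanoyl}-3-hydroxyphenyl (3S)-3-[(tert-butyldimethylsilyl)oxy]-3-phenylpropanoate | O=C(C[C@H](O[Si](C)(C)C(C)(C)C)c1ccccc1)Oc1cc(OCc2ccccc2)cc(O)c1C(=O)CCc1ccc(OCc2ccccc2)cc1
F7 | step 1 | 3-[4-(benzyloxy)phenyl]-1-[2,4,6-tris(benzyloxy)phenyl]propan-1-one | O=C(CCc1ccc(OCc2ccccc2)cc1)c1c(OCc2ccccc2)cc(OCc2ccccc2)cc1OCc1ccccc1
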